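**Retrosynthetic overview**
- Target ⇐ desilylation, C3 acetylation and β-face cis-dihydroxylation of a cis-fused dauca-3,7-diene.
- That cyclopentene ⇐ Luche reduction and Myers reductive 1,3-transposition of a bicyclic enone, which sets H-5.
- Bicyclic enone ⇐ one intramolecular Pauson–Khand [2+2+1] of an acyclic (Z)-1,8-enyne with CO: the five- and seven-membered rings form together and C1 is set.
- Enyne ⇐ CBS reduction and esterification of a (Z)-enynone, made by alkynyllithium opening of (S)-6-isopropenyl-4-methyl-5,6-dihydropyran-2-one.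
- Lactone (a temporary ring, formed first and opened again) ⇐ asymmetric vinylogous Mukaiyama aldol–lactonisation of methacrolein; it fixes C10 and the Z-alkene.

Locants follow daucane numbering: C1 quaternary ring-fusion carbon (angular methyl), C2 ring CH2, C3, C4 (isopropyl), C5 ring-fusion CH, C6, C7, C8 (ring methyl), C9, C10. β is the face of the angular methyl. TBS = tert-butyldimethylsilyl. The target is (1S,3S,4R,5R,6S,10S): 3β-OAc, 4β-OH, 5β-H (cis-fused), 6α-ester, 10β-OH.

Assumption: the senses of induction in steps 2 and 4 follow the usual models; if a first run shows the opposite sense, the mirror-image ligand or catalyst is used and nothing else changes.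

**Step 1**
Reactants: 1 ethyl 3-methylbut-2-enoate
Product: 2 1-ethoxy-3-methyl-1-(trimethylsilyloxy)buta-1,3-diene
Conditions: LiN(iPr)2 (1.1 equiv), THF, −78 °C; Me3SiCl, −78 °C → rt; distil
Reagents that add atoms: chlorotrimethylsilane, C[Si](C)(C)Cl
Why: Kinetic γ-deprotonation of the senecioate and O-silylation of the extended enolate give the silyl dienolate (silyl ketene acetal formation); no stereocentre is formed.

**Step 2**
Reactants: 2 1-ethoxy-3-methyl-1-(trimethylsilyloxy)buta-1,3-diene; 3 methacrolein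
Product: 5 (S)-4-methyl-6-(prop-1-en-2-yl)-5,6-dihydro-2H-pyran-2-one, via monovalent copper aldolate 4 (not isolated)
Conditions: Cu(OTf)2 (10 mol %), (S)-2,2'-bis(di-p-tolylphosphino)-1,1'-binaphthyl [(S)-Tol-BINAP] (11 mol %), (Bu4N)(Ph3SiF2) (20 mol %), THF, −78 → 0 °C
Reagents that add atoms: none
Why: Catalytic asymmetric vinylogous Mukaiyama aldol: the Tol-BINAP-bound monovalent copper dienolate adds through its γ-carbon to one enantioface of the aldehyde to set C10 as S, and only the (Z)-aldolate can lactonise, which locks the future ring alkene as Z.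

**Step 3**
Reactants: 5 (S)-4-methyl-6-(prop-1-en-2-yl)-5,6-dihydro-2H-pyran-2-one; 6 3-methylbut-1-yne
Product: 9 (3S,5Z)-3-[(tert-butyldimethylsilyl)oxy]-2,5,10-trimethylundeca-1,5-dien-8-yn-7-one, via (3-methylbut-1-yn-1-yl)lithium 7 (not isolated), via ring-opened lithium alkoxide 8 (not isolated)
Conditions: 6, n-BuLi, THF, −78 °C; add 5, −78 °C; tBuMe2SiOTf, −78 → −20 °C
Reagents that add atoms: tert-butyldimethylsilyl trifluoromethanesulfonate, CC(C)(C)[Si](C)(C)OS(=O)(=O)C(F)(F)F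
Why: Acyl substitution at the lactone: the alkynyllithium adds once (the lactolate does not accept a second equivalent at −78 °C) and the silyl triflate captures the ring-opened secondary alkoxide of the conjugated ynone, so C10 and the Z-alkene are carried over unchanged.

**Step 4**
Reactants: 9 (3S,5Z)-3-[(tert-butyldimethylsilyl)oxy]-2,5,10-trimethylundeca-1,5-dien-8-yn-7-one
Product: 10 (3S,5Z,7S)-3-[(tert-butyldimethylsilyl)oxy]-2,5,10-trimethylundeca-1,5-dien-8-yn-7-ol
Conditions: (S)-1-methyl-3,3-diphenyltetrahydro-1H,3H-pyrrolo[1,2-c][1,3,2]oxazaborole [(S)-Me-CBS] (20 mol %), catecholborane (1.5 equiv), toluene, −78 °C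
Reagents that add atoms: none
Why: Corey–Bakshi–Shibata reduction: the ketone binds to boron anti to its bulkier β,β-disubstituted Z-alkenyl arm (the rod-like alkynyl arm is the small group) and hydride is delivered intramolecularly to one face to give the 7S carbinol, while catecholborane leaves the alkenes and alkyne alone at −78 °C.

**Step 5**
Reactants: 11 4-hydroxybenzoic acid
Product: 13 4-[(tert-butyldimethylsilyl)oxy]benzoic acid, via bis-silylated acid 12 (not isolated)
Conditions: tBuMe2SiCl (2.3 equiv), imidazole, DMF, rt; AcOH/THF/H2O, rt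
Reagents that add atoms: tert-butyldimethylsilyl chloride, CC(C)(C)[Si](C)(C)Cl
Why: Silylation of both acidic hydroxyls followed by chemoselective hydrolysis of the much more labile silyl ester; no stereocentre.

**Step 6**
Reactants: 10 (3S,5Z,7S)-3-[(tert-butyldimethylsilyl)oxy]-2,5,10-trimethylundeca-1,5-dien-8-yn-7-ol; 13 4-[(tert-butyldimethylsilyl)oxy]benzoic acid
Product: 14 (3S,5Z,7S)-3-[(tert-butyldimethylsilyl)oxy]-2,5,10-trimethylundeca-1,5-dien-8-yn-7-yl 4-[(tert-butyldimethylsilyl)oxy]benzoate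
Conditions: N-ethyl-N'-(3-dimethylaminopropyl)carbodiimide hydrochloride (EDC·HCl), 4-(dimethylamino)pyridine (cat.), CH2Cl2, 0 °C → rt
Reagents that add atoms: none
Why: Steglich esterification acylates oxygen without breaking the C7–O bond, so the propargylic centre keeps its S configuration (it becomes C6 of the ring system).

**Step 7**
Reactants: 14 (3S,5Z,7S)-3-[(tert-butyldimethylsilyl)oxy]-2,5,10-trimethylundeca-1,5-dien-8-yn-7-yl 4-[(tert-butyldimethylsilyl)oxy]benzoate
Product: 16 (1S,6S,10S)-10-[(tert-butyldimethylsilyl)oxy]-3-oxodauca-4,7-dien-6-yl 4-[(tert-butyldimethylsilyl)oxy]benzoate, via hexacarbonyldicobalt alkyne complex 15 (not isolated)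
Conditions: Co2(CO)8 (1.1 equiv), CH2Cl2, rt; then N-methylmorpholine N-oxide (8 equiv), CH2Cl2 (0.01 M), 0 °C → rt
Reagents that add atoms: dicobalt octacarbonyl (source of the C3 carbonyl), [C-]#[O+].[C-]#[O+].[C-]#[O+].[C-]#[O+].[C-]#[O+].[C-]#[O+].[C-]#[O+].[C-]#[O+].[Co].[Co]
Why: Proposed new method: intramolecular Pauson–Khand [2+2+1] of a 1,8-enyne with a 1,1-disubstituted alkene, in which the Z-alkene of the tether holds the cobalt-bound alkyne and the isopropenyl group cis, exo-mode alkene insertion into the Co–C5 bond forms C5–C1 (seven-membered ring and quaternary C1) and CO insertion with reductive elimination forms C2–C3–C4 (cyclopentenone), the closest known reaction type being Pauson–Khand closure of cis-alkene- or arene-constrained 1,8-enynes to bicyclo[5.3.0]decenones; C1 is set in the insertion step through a chair-like transition state with the C10 silyloxy group anti to the forming bond (H-10 eclipsing the =CH2) and the C6 ester perpendicular to the alkyne–cobalt plane (no A(1,3) strain with the isopropyl-bearing carbon), which puts the methyl cis to O-10 and trans to O-6.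

**Step 8**
Reactants: 16 (1S,6S,10S)-10-[(tert-butyldimethylsilyl)oxy]-3-oxodauca-4,7-dien-6-yl 4-[(tert-butyldimethylsilyl)oxy]benzoate
Product: 17 (1S,3R,6S,10S)-10-[(tert-butyldimethylsilyl)oxy]-3-hydroxydauca-4,7-dien-6-yl 4-[(tert-butyldimethylsilyl)oxy]benzoate
Conditions: NaBH4, CeCl3·7H2O, MeOH/THF, −78 °C
Reagents that add atoms: none
Why: Luche 1,2-reduction: hydride attacks the cerium-activated carbonyl on the β face, next to the small angular methyl and away from the C10 arm of the seven-membered ring that covers the α face, giving the 3α (3R) allylic alcohol without conjugate reduction or loss of the γ-ester.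

**Step 9**
Reactants: 17 (1S,3R,6S,10S)-10-[(tert-butyldimethylsilyl)oxy]-3-hydroxydauca-4,7-dien-6-yl 4-[(tert-butyldimethylsilyl)oxy]benzoate
Product: 20 (1S,5R,6S,10S)-10-[(tert-butyldimethylsilyl)oxy]dauca-3,7-dien-6-yl 4-[(tert-butyldimethylsilyl)oxy]benzoate, via allylic sulfonylhydrazine 18 (not isolated), via allylic diazene 19 (not isolated)
Conditions: 2-nitrobenzenesulfonohydrazide, PPh3, DEAD, THF, −30 °C; then rt
Reagents that add atoms: none
Why: Myers reductive 1,3-transposition: Mitsunobu displacement by the sulfonylhydrazine inverts C3 (nitrogen β), loss of arenesulfinic acid gives the monoalkyl diazene, and its retro-ene loss of N2 transfers hydrogen suprafacially to the β face of C5 while the alkene moves to C3=C4, which sets the cis ring fusion.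

**Step 10**
Reactants: 20 (1S,5R,6S,10S)-10-[(tert-butyldimethylsilyl)oxy]dauca-3,7-dien-6-yl 4-[(tert-butyldimethylsilyl)oxy]benzoate
Product: 21 (1S,3S,4R,5R,6S,10S)-10-[(tert-butyldimethylsilyl)oxy]-3,4-dihydroxydauc-7-en-6-yl 4-[(tert-butyldimethylsilyl)oxy]benzoate
Conditions: OsO4 (5 mol %), N-methylmorpholine N-oxide, acetone/H2O, 0 °C
Reagents that add atoms: osmium tetroxide (oxygen-transfer catalyst), O=[Os](=O)(=O)=O; N-methylmorpholine N-oxide, C[N+]1([O-])CCOCC1; water, O
Why: Upjohn syn-dihydroxylation: OsO4 adds to the cyclopentene from its β face because the α face is covered by C6 and its ester on the allylic carbon C5, giving the 3β,4β-diol (3S,4R), and the C7=C8 alkene reacts more slowly because the allylic ester deactivates it.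

**Step 11**
Reactants: 21 (1S,3S,4R,5R,6S,10S)-10-[(tert-butyldimethylsilyl)oxy]-3,4-dihydroxydauc-7-en-6-yl 4-[(tert-butyldimethylsilyl)oxy]benzoate
Product: 22 (1S,3S,4R,5R,6S,10S)-3-acetoxy-10-[(tert-butyldimethylsilyl)oxy]-4-hydroxydauc-7-en-6-yl 4-[(tert-butyldimethylsilyl)oxy]benzoate
Conditions: Ac2O, pyridine, 4-(dimethylamino)pyridine (cat.), CH2Cl2, 0 °C
Reagents that add atoms: acetic anhydride, CC(=O)OC(C)=O
Why: Nucleophile-catalysed acylation of the only free secondary hydroxyl (C3); the tertiary C4 hydroxyl does not react under these conditions and no stereocentre is touched.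

**Step 12**
Reactants: 22 (1S,3S,4R,5R,6S,10S)-3-acetoxy-10-[(tert-butyldimethylsilyl)oxy]-4-hydroxydauc-7-en-6-yl 4-[(tert-butyldimethylsilyl)oxy]benzoate
Product: 23 (1S,3S,4R,5R,6S,10S)-3-acetoxy-4,10-dihydroxydauc-7-en-6-yl 4-hydroxybenzoate
Conditions: Bu4NF, AcOH (1:1), THF, 0 °C → rt
Reagents that add atoms: none
Why: Fluoride-induced cleavage of both Si–O bonds, with acetic acid protonating the liberated phenoxide and alkoxide before they can attack or shift the two esters; no stereocentre is touched.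

**Compound list**
1 | ethyl 3-methylbut-2-enoate | CCOC(=O)C=C(C)C | starting material
2 | 1-ethoxy-3-methyl-1-(trimethylsilyloxy)buta-1,3-diene (ketene acetal isomer mixture) | C=C(C)C=C(OCC)O[Si](C)(C)C | intermediate
3 | methacrolein (2-methylprop-2-enal) | C=C(C)C=O | starting material
4 | ethyl (2Z,5S)-5-hydroxy-3,6-dimethylhepta-2,6-dienoate, monovalent copper alkoxide | CCOC(=O)/C=C(C)\C[C@H](O[Cu])C(C)=C | intermediate
5 | (S)-4-methyl-6-(prop-1-en-2-yl)-5,6-dihydro-2H-pyran-2-one | C=C(C)[C@@H]1CC(C)=CC(=O)O1 | intermediate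
6 | 3-methylbut-1-yne | CC(C)C#C | starting material
7 | (3-methylbut-1-yn-1-yl)lithium | CC(C)C#C[Li] | intermediate
8 | lithium (3S,5Z)-2,5,10-trimethyl-7-oxoundeca-1,5-dien-8-yn-3-olate (in equilibrium with its cyclic lactolate) | C=C(C)[C@@H](O[Li])C/C(C)=C\C(=O)C#CC(C)C | intermediate
9 | (3S,5Z)-3-[(TBS)oxy]-2,5,10-trimethylundeca-1,5-dien-8-yn-7-one | C=C(C)[C@@H](O[Si](C)(C)C(C)(C)C)C/C(C)=C\C(=O)C#CC(C)C | intermediate
10 | (3S,5Z,7S)-3-[(TBS)oxy]-2,5,10-trimethylundeca-1,5-dien-8-yn-7-ol | C=C(C)[C@@H](O[Si](C)(C)C(C)(C)C)C/C(C)=C\[C@H](O)C#CC(C)C | intermediate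
11 | 4-hydroxybenzoic acid | OC(=O)c1ccc(O)cc1 | starting material
12 | tert-butyldimethylsilyl 4-[(TBS)oxy]benzoate | CC(C)(C)[Si](C)(C)OC(=O)c1ccc(O[Si](C)(C)C(C)(C)C)cc1 | intermediate
13 | 4-[(TBS)oxy]benzoic acid | OC(=O)c1ccc(O[Si](C)(C)C(C)(C)C)cc1 | intermediate
14 | (3S,5Z,7S)-3-[(TBS)oxy]-2,5,10-trimethylundeca-1,5-dien-8-yn-7-yl 4-[(TBS)oxy]benzoate | C=C(C)[C@@H](O[Si](C)(C)C(C)(C)C)C/C(C)=C\[C@H](OC(=O)c1ccc(O[Si](C)(C)C(C)(C)C)cc1)C#CC(C)C | intermediate
15 | hexacarbonyldicobalt complex of 14 (Co2(CO)6 bridging the C8≡C9 alkyne) | C=C(C)[C@@H](O[Si](C)(C)C(C)(C)C)C/C(C)=C\[C@H](OC(=O)c1ccc(O[Si](C)(C)C(C)(C)C)cc1)[C]23[C]4(C(C)C)[Co]2(=C=O)(=C=O)(=C=O)[Co]34(=C=O)(=C=O)=C=O | intermediate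
16 | (1S,6S,10S)-10-[(TBS)oxy]-3-oxodauca-4,7-dien-6-yl 4-[(TBS)oxy]benzoate | O=C1C[C@]2(C)[C@@H](O[Si](C)(C)C(C)(C)C)CC(C)=C[C@H](OC(=O)c3ccc(O[Si](C)(C)C(C)(C)C)cc3)C2=C1C(C)C | intermediate
17 | (1S,3R,6S,10S)-10-[(TBS)oxy]-3-hydroxydauca-4,7-dien-6-yl 4-[(TBS)oxy]benzoate (3α-OH) | O[C@@H]1C[C@]2(C)[C@@H](O[Si](C)(C)C(C)(C)C)CC(C)=C[C@H](OC(=O)c3ccc(O[Si](C)(C)C(C)(C)C)cc3)C2=C1C(C)C | intermediate
18 | (1S,3S,6S,10S)-10-[(TBS)oxy]-3-[1-(2-nitrophenylsulfonyl)hydrazin-1-yl]dauca-4,7-dien-6-yl 4-[(TBS)oxy]benzoate | NN(S(=O)(=O)c4ccccc4[N+](=O)[O-])[C@H]1C[C@]2(C)[C@@H](O[Si](C)(C)C(C)(C)C)CC(C)=C[C@H](OC(=O)c3ccc(O[Si](C)(C)C(C)(C)C)cc3)C2=C1C(C)C | intermediate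
19 | (1S,3S,6S,10S)-10-[(TBS)oxy]-3-diazenyldauca-4,7-dien-6-yl 4-[(TBS)oxy]benzoate | N=N[C@H]1C[C@]2(C)[C@@H](O[Si](C)(C)C(C)(C)C)CC(C)=C[C@H](OC(=O)c3ccc(O[Si](C)(C)C(C)(C)C)cc3)C2=C1C(C)C | intermediate
20 | (1S,5R,6S,10S)-10-[(TBS)oxy]dauca-3,7-dien-6-yl 4-[(TBS)oxy]benzoate (cis-fused, H-5β) | C1=C(C(C)C)[C@H]2[C@@H](OC(=O)c3ccc(O[Si](C)(C)C(C)(C)C)cc3)C=C(C)C[C@H](O[Si](C)(C)C(C)(C)C)[C@@]2(C)C1 | intermediate
21 | (1S,3S,4R,5R,6S,10S)-10-[(TBS)oxy]-3,4-dihydroxydauc-7-en-6-yl 4-[(TBS)oxy]benzoate | O[C@H]1C[C@]2(C)[C@@H](O[Si](C)(C)C(C)(C)C)CC(C)=C[C@H](OC(=O)c3ccc(O[Si](C)(C)C(C)(C)C)cc3)[C@@H]2[C@]1(O)C(C)C | intermediate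
22 | (1S,3S,4R,5R,6S,10S)-3-acetoxy-10-[(TBS)oxy]-4-hydroxydauc-7-en-6-yl 4-[(TBS)oxy]benzoate | CC(=O)O[C@H]1C[C@]2(C)[C@@H](O[Si](C)(C)C(C)(C)C)CC(C)=C[C@H](OC(=O)c3ccc(O[Si](C)(C)C(C)(C)C)cc3)[C@@H]2[C@]1(O)C(C)C | intermediate
23 | (1S,3S,4R,5R,6S,10S)-3-acetoxy-4,10-dihydroxydauc-7-en-6-yl 4-hydroxybenzoate (CNP0146780.2) | CC(=O)O[C@H]1C[C@]2(C)[C@@H](O)CC(C)=C[C@H](OC(=O)c3ccc(O)cc3)[C@@H]2[C@]1(O)C(C)C | target

**Step count and risks**
Total steps: 12. Longest linear sequence: 11 (steps 1–4 and 6–12; step 5 is a one-step side branch).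

Steps most likely to fail:

1. Step 7 (Pauson–Khand closure). The risks are loss of the propargylic ester at the cobalt cluster and closure to the wrong C1 epimer; the C1 prediction is the least secure stereochemical call in the route. The fallback sets out from 9 and comes back at 16. Ketone 9 is reduced with the mirror-image catalyst ((R)-Me-CBS, catecholborane) to the C7-epimeric carbinol (3S,5Z,7R)-3-[(TBS)oxy]-2,5,10-trimethylundeca-1,5-dien-8-yn-7-ol F3. With its propargylic hydroxyl left free, this is complexed with Co2(CO)8 to the hexacarbonyldicobalt complex of that alkynol F4 and cyclised with N-methylmorpholine N-oxide to the hydroxy enone (1S,6R,10S)-10-[(TBS)oxy]-6-hydroxydauca-4,7-dien-3-one F5. Here the propargylic oxygen lies on the same side as the angular substituent, the usual outcome of such closures with propargylic oxygen substituents. Mitsunobu esterification of F5 with acid 13 (PPh3, DIAD, toluene, 0 °C) then inverts C6 and gives 16.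

2. Step 9 (hydrogen delivery to C5; it depends on the facial outcome of step 8 and on a Mitsunobu reaction at a hindered cyclopentenyl carbinol). The fallback sets out from 16 and comes back at 19, and so at 20. Enone 16 is condensed with TsNHNH2 (EtOH, AcOH cat., 50 °C) to the tosylhydrazone of 16 F6. Catecholborane (CHCl3, 0 °C) adds hydride to C3 to give the allylic tosylhydrazine (1S,3S,6S,10S)-10-[(TBS)oxy]-3-(2-tosylhydrazin-1-yl)dauca-4,7-dien-6-yl 4-[(TBS)oxy]benzoate F7, and NaOAc·3H2O at reflux expels sulfinate to give diazene 19, which collapses to 20. In this sequence H-5 ends on the face opposite to the one attacked by hydride at C3, whereas the Luche–Myers pair puts it on the same face. It is therefore the route of choice if hydride proves to attack the α face, which would send step 9 to the trans-fused isomer.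

3. Step 3 (one-pot alkynylation and silylation; the risks are a second acetylide addition once the lactolate opens, silylation at the lactolate oxygen and γ-deprotonation of the lactone). The fallback sets out from 5 and comes back at 9. Lactone 5 is opened with Me(MeO)NH·HCl and AlMe3 (CH2Cl2, 0 °C) to the Weinreb amide (2Z,5S)-5-hydroxy-N-methoxy-N,3,6-trimethylhepta-2,6-dienamide F1. Silylation (tBuMe2SiCl, imidazole, DMF) gives its silyl ether (2Z,5S)-5-[(TBS)oxy]-N-methoxy-N,3,6-trimethylhepta-2,6-dienamide F2. F2 takes up lithium acetylide 7 (THF, −78 °C) as a stable chelate that collapses only on work-up, giving 9 without over-addition.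

**Further compounds**
F1 | step 3 | (2Z,5S)-5-hydroxy-N-methoxy-N,3,6-trimethylhepta-2,6-dienamide | C=C(C)[C@@H](O)C/C(C)=C\C(=O)N(C)OC
F2 | step 3 | (2Z,5S)-5-[(TBS)oxy]-N-methoxy-N,3,6-trimethylhepta-2,6-dienamide | C=C(C)[C@@H](O[Si](C)(C)C(C)(C)C)C/C(C)=C\C(=O)N(C)OC
F3 | step 7 | (3S,5Z,7R)-3-[(TBS)oxy]-2,5,10-trimethylundeca-1,5-dien-8-yn-7-ol | C=C(C)[C@@H](O[Si](C)(C)C(C)(C)C)C/C(C)=C\[C@@H](O)C#CC(C)C
F4 | step 7 | hexacarbonyldicobalt complex of F3 | C=C(C)[C@@H](O[Si](C)(C)C(C)(C)C)C/C(C)=C\[C@@H](O)[C]12[C]3(C(C)C)[Co]1(=C=O)(=C=O)(=C=O)[Co]23(=C=O)(=C=O)=C=O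
F5 | step 7 | (1S,6R,10S)-10-[(TBS)oxy]-6-hydroxydauca-4,7-dien-3-one | O=C1C[C@]2(C)[C@@H](O[Si](C)(C)C(C)(C)C)CC(C)=C[C@@H](O)C2=C1C(C)C
F6 | step 9 | tosylhydrazone of 16 | Cc1ccc(cc1)S(=O)(=O)NN=C1C[C@]2(C)[C@@H](O[Si](C)(C)C(C)(C)C)CC(C)=C[C@H](OC(=O)c3ccc(O[Si](C)(C)C(C)(C)C)cc3)C2=C1C(C)C
F7 | step 9 | (1S,3S,6S,10S)-10-[(TBS)oxy]-3-(2-tosylhydrazin-1-yl)dauca-4,7-dien-6-yl 4-[(TBS)oxy]benzoate | Cc1ccc(cc1)S(=O)(=O)NN[C@H]1C[C@]2(C)[C@@H](O[Si](C)(C)C(C)(C)C)CC(C)=C[C@H](OC(=O)c3ccc(O[Si](C)(C)C(C)(C)C)cc3)C2=C1C(C)C
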